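## Retrosynthetic overview

1. Triene C2′–C3′ bond: Stille coupling of the epoxyquinol vinylstannane 23 with the bromodienamide 29 (from glutaconaldehyde salt 24 and the bought aminocyclopentenone 27).
2. Oxirane of 23: syn-selective nucleophilic epoxidation of the enantiopure p-quinol amide 22. Its enamide comes from the α-azido enone 12 by loss of N2 and N-acylation with acid chloride 19 (from methyl (R)-lactate 13).
3. Quaternary carbinol of 12: [2,3]-sigmatropic rearrangement of the allylic selenoxide 6, which carries oxygen across one ring face from C3 to C1 of a shikimate-derived azido alcohol 5.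
4. Rings, in order: the carbocycle is bought in (−)-shikimic acid 1; a transient 4,5-oxirane is closed in step 2 and opened in step 4; the final oxirane is formed in step 15; the cyclopentenone is bought in 27.

Assumption: 24 and 27 are catalogue chemicals; the target is made with the configuration written in its SMILES, (1S,5S,6R) in the core and (4R) in the acyl chain.

## Route

Step 1
Reactants: 1 (−)-shikimic acid [(3R,4S,5R)-3,4,5-trihydroxycyclohex-1-ene-1-carboxylic acid]
Product: 2 methyl shikimate [methyl (3R,4S,5R)-3,4,5-trihydroxycyclohex-1-ene-1-carboxylate]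
Conditions: MeOH, p-TsOH·H2O (cat.), reflux
Reagents that add atoms: methanol, CO
Why: Fischer esterification of the acid, with none of the three bought stereocentres touched.

Step 2
Reactants: 2 methyl shikimate
Product: 3 methyl (3R,4R,5S)-4,5-epoxy-3-hydroxycyclohex-1-ene-1-carboxylate (oxirane cis to the 3-OH)
Conditions: PPh3, DEAD, THF, 0 °C → rt
Reagents that add atoms: none
Why: Mitsunobu cyclodehydration in which the unhindered C5–OH is activated and displaced by the trans C4 oxygen with inversion at C5, leaving only the allylic C3–OH free.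

Step 3
Reactants: 3 methyl (3R,4R,5S)-4,5-epoxy-3-hydroxycyclohex-1-ene-1-carboxylate
Product: 4 methyl (3S,4S,5S)-4,5-epoxy-3-(phenylselanyl)cyclohex-1-ene-1-carboxylate (SePh trans to the oxirane)
Conditions: N-(phenylselanyl)phthalimide, PBu3, THF, 0 °C → rt
Reagents that add atoms: N-(phenylselanyl)phthalimide, O=C1N([Se]c2ccccc2)C(=O)c2ccccc12
Why: Mitsunobu-type (Grieco) dehydrative selenation in which PhSe− displaces the C3 alkoxyphosphonium by SN2, so the bought C3 centre is inverted cleanly.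

Step 4
Reactants: 4 methyl (3S,4S,5S)-4,5-epoxy-3-(phenylselanyl)cyclohex-1-ene-1-carboxylate
Product: 5 methyl (3S,4S,5R)-5-azido-4-hydroxy-3-(phenylselanyl)cyclohex-1-ene-1-carboxylate
Conditions: NaN3, NH4Cl, MeOH/H2O (8:1), 65 °C
Reagents that add atoms: sodium azide NaN3, [Na+].[N-]=[N+]=[N-]
Why: SN2 epoxide opening by azide at C5, away from C4 which is shielded by the neighbouring SePh group; both centres formed here are lost later (C4 becomes the ketone, C5 becomes sp2).

Step 5
Reactants: 5 methyl (3S,4S,5R)-5-azido-4-hydroxy-3-(phenylselanyl)cyclohex-1-ene-1-carboxylate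
Product: 8 methyl (1S,4R,5R)-5-azido-1,4-dihydroxycyclohex-2-ene-1-carboxylate, via selenoxide 6 (not isolated), via selenenate ester 7 (not isolated)
Conditions: 30% H2O2, pyridine, CH2Cl2, 0 °C → rt
Reagents that add atoms: hydrogen peroxide, OO
Why: Selenide oxidation followed by the [2,3]-sigmatropic selenoxide-to-selenenate rearrangement delivers oxygen suprafacially from C3 to C1, so the inverted C3 centre sets the quaternary carbinol as (1S) before the selenenate is cleaved in situ.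

Step 6
Reactants: 8 methyl (1S,4R,5R)-5-azido-1,4-dihydroxycyclohex-2-ene-1-carboxylate
Product: 10 (1S,4R,5R)-5-azido-1-ethynylcyclohex-2-ene-1,4-diol, via hydroxy aldehyde 9 (not isolated)
Conditions: i-Bu2AlH, CH2Cl2, −78 °C; then MeOH, K2CO3, dimethyl (1-diazo-2-oxopropyl)phosphonate, −78 °C → rt
Reagents that add atoms: dimethyl (1-diazo-2-oxopropyl)phosphonate, COP(=O)(OC)C(=[N+]=[N-])C(C)=O
Why: Partial reduction of the α-hydroxy ester to a chelated aluminium hemiacetal followed by Ohira–Bestmann (Seyferth–Gilbert) homologation of the released aldehyde, which cannot epimerise because the carbinol is quaternary.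

Step 7
Reactants: 10 (1S,4R,5R)-5-azido-1-ethynylcyclohex-2-ene-1,4-diol
Product: 11 (1S,4R,5R)-5-azido-1-[(E)-2-(tributylstannyl)ethenyl]cyclohex-2-ene-1,4-diol
Conditions: Bu3SnH, PdCl2(PPh3)2 (3 mol %), THF, 0 °C
Reagents that add atoms: tributyltin hydride Bu3SnH, CCCC[SnH](CCCC)CCCC
Why: Palladium-catalysed syn-hydrostannation of the terminal alkyne, with the bulky tertiary carbinol steering tin to the distal carbon to give the (E)-vinylstannane.

Step 8
Reactants: 11 (1S,4R,5R)-5-azido-1-[(E)-2-(tributylstannyl)ethenyl]cyclohex-2-ene-1,4-diol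
Product: 12 (4S,6R)-6-azido-4-hydroxy-4-[(E)-2-(tributylstannyl)ethenyl]cyclohex-2-en-1-one
Conditions: MnO2, CH2Cl2, rt
Reagents that add atoms: none
Why: Allylic oxidation by MnO2 converts only the secondary allylic alcohol to the enone, leaving the tertiary carbinol, the azide and the stannane untouched.

Step 9
Reactants: 13 methyl (R)-lactate
Product: 14 methyl (R)-2-[(trifluoromethanesulfonyl)oxy]propanoate
Conditions: Tf2O, 2,6-lutidine, CH2Cl2, −78 → 0 °C
Reagents that add atoms: triflic anhydride, O=S(=O)(OS(=O)(=O)C(F)(F)F)C(F)(F)F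
Why: O-sulfonylation of the secondary alcohol with retention makes the bought stereocentre an SN2 electrophile.

Step 10
Reactants: 14 methyl (R)-2-[(trifluoromethanesulfonyl)oxy]propanoate
Product: 15 methyl (R)-2-methylhexanoate
Conditions: Bu2CuLi, Et2O, −78 °C
Reagents that add atoms: lithium dibutylcuprate Bu2CuLi, [Li+].CCCC[Cu-]CCCC
Why: SN2 displacement of the α-triflate by the Gilman cuprate with clean inversion turns the lactate centre into the methyl-bearing (R) centre of the side chain.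

Step 11
Reactants: 15 methyl (R)-2-methylhexanoate
Product: 17 ethyl (2E,4R)-2,4-dimethyloct-2-enoate, via (R)-2-methylhexanal 16 (not isolated)
Conditions: i-Bu2AlH, CH2Cl2, −78 °C; then Ph3P=C(CH3)CO2Et, −78 °C → rt
Reagents that add atoms: ethyl 2-(triphenylphosphoranylidene)propanoate, CCOC(=O)C(C)=P(c1ccccc1)(c1ccccc1)c1ccccc1
Why: Half-reduction of the ester and Wittig olefination with the stabilised ylide in the same flask gives the (E)-enoate without isolating the epimerisable α-chiral aldehyde.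

Step 12
Reactants: 17 ethyl (2E,4R)-2,4-dimethyloct-2-enoate
Product: 18 (2E,4R)-2,4-dimethyloct-2-enoic acid
Conditions: LiOH, THF/MeOH/H2O, rt; then 1 M HCl
Reagents that add atoms: lithium hydroxide LiOH, [Li+].[OH-]
Why: Saponification of the conjugated ester, with the γ-stereocentre not acidic under these conditions.

Step 13
Reactants: 18 (2E,4R)-2,4-dimethyloct-2-enoic acid
Product: 19 (2E,4R)-2,4-dimethyloct-2-enoyl chloride
Conditions: (COCl)2, DMF (cat.), CH2Cl2, 0 °C → rt
Reagents that add atoms: oxalyl chloride, O=C(Cl)C(=O)Cl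
Why: Acid chloride formation through the Vilsmeier-type chloroiminium catalyst gives an acylating agent strong enough for a weakly nucleophilic enamine nitrogen.

Step 14
Reactants: 12 (4S,6R)-6-azido-4-hydroxy-4-[(E)-2-(tributylstannyl)ethenyl]cyclohex-2-en-1-one; 19 (2E,4R)-2,4-dimethyloct-2-enoyl chloride
Product: 22 (2E,4R)-N-[(3R)-3-hydroxy-6-oxo-3-[(E)-2-(tributylstannyl)ethenyl]cyclohexa-1,4-dien-1-yl]-2,4-dimethyloct-2-enamide, via imino ketone 20 (not isolated), via aminodienone 21 (not isolated)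
Conditions: DBU (0.2 eq), Et3N (3 eq), CH2Cl2, 0 °C → rt; then 19, DMAP (cat.), 0 °C
Reagents that add atoms: none
Why: Base-induced loss of N2 from the α-azido ketone gives the α-imino ketone, which tautomerises to the 2-aminodienone and is N-acylated, so the azide acts as internal oxidant for the enamide double bond while the carbinol centre is untouched.

Step 15
Reactants: 22 (2E,4R)-N-[(3R)-3-hydroxy-6-oxo-3-[(E)-2-(tributylstannyl)ethenyl]cyclohexa-1,4-dien-1-yl]-2,4-dimethyloct-2-enamide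
Product: 23 (2E,4R)-N-[(1S,5R,6R)-5-hydroxy-2-oxo-5-[(E)-2-(tributylstannyl)ethenyl]-7-oxabicyclo[4.1.0]hept-3-en-3-yl]-2,4-dimethyloct-2-enamide
Conditions: t-BuOOH (in decane), DBU, CH2Cl2, 0 °C
Reagents that add atoms: tert-butyl hydroperoxide, CC(C)(C)OO
Why: Weitz–Scheffer nucleophilic epoxidation attacks only the unsubstituted enone double bond, from the face of the hydrogen-bonding tertiary OH and anti to the bulky stannylvinyl group, so the carbinol centre sets both oxirane carbons syn to OH.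

Step 16
Reactants: 24 glutaconaldehyde potassium salt [potassium (1E,3E)-5-oxopenta-1,3-dien-1-olate]
Product: 25 (2E,4E)-5-bromopenta-2,4-dienal
Conditions: Ph3PBr2, CH2Cl2, 0 °C → rt
Reagents that add atoms: dibromotriphenylphosphorane Ph3PBr2, BrP(Br)(c1ccccc1)(c1ccccc1)c1ccccc1
Why: Deoxybromination of the vinylogous enolate through its O-phosphonium salt (addition–elimination by bromide) gives the thermodynamically favoured (E,E)-bromodienal.

Step 17
Reactants: 25 (2E,4E)-5-bromopenta-2,4-dienal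
Product: 26 (2E,4E)-5-bromopenta-2,4-dienoic acid
Conditions: NaClO2, NaH2PO4, 2-methylbut-2-ene, t-BuOH/H2O, rt
Reagents that add atoms: sodium chlorite NaClO2, [Na+].[O-]Cl=O
Why: Pinnick oxidation converts the enal to the acid without touching the bromodiene.

Step 18
Reactants: 26 (2E,4E)-5-bromopenta-2,4-dienoic acid; 27 2-amino-3-hydroxycyclopent-2-en-1-one hydrochloride
Product: 29 (2E,4E)-5-bromo-N-(2-hydroxy-5-oxocyclopent-1-en-1-yl)penta-2,4-dienamide, via bromodienoyl chloride 28 (not isolated)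
Conditions: (COCl)2, DMF (cat.), CH2Cl2, 0 °C; then 27, Et3N, THF, 0 °C → rt
Reagents that add atoms: none
Why: Acid chloride amidation of the enaminone nitrogen, with any O-acylated enol reverting to the more stable vinylogous-acid amide.

Step 19
Reactants: 23 (2E,4R)-N-[(1S,5R,6R)-5-hydroxy-2-oxo-5-[(E)-2-(tributylstannyl)ethenyl]-7-oxabicyclo[4.1.0]hept-3-en-3-yl]-2,4-dimethyloct-2-enamide; 29 (2E,4E)-5-bromo-N-(2-hydroxy-5-oxocyclopent-1-en-1-yl)penta-2,4-dienamide
Product: 30 (2E,4R)-N-[(1S,5S,6R)-5-hydroxy-5-[(1E,3E,5E)-7-[(2-hydroxy-5-oxocyclopent-1-en-1-yl)amino]-7-oxohepta-1,3,5-trien-1-yl]-2-oxo-7-oxabicyclo[4.1.0]hept-3-en-3-yl]-2,4-dimethyloct-2-enamide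
Conditions: PdCl2(MeCN)2 (5 mol %), DMF, rt, dark
Reagents that add atoms: none
Why: Stille cross-coupling joins the two sp2 carbons with retention of all three alkene geometries under neutral conditions that spare the epoxy enone, the free tertiary alcohol and the acidic enol.

## Compound list

1 | (−)-shikimic acid, (3R,4S,5R)-3,4,5-trihydroxycyclohex-1-ene-1-carboxylic acid | O=C(O)C1=C[C@@H](O)[C@@H](O)[C@H](O)C1 | starting material
2 | methyl (3R,4S,5R)-3,4,5-trihydroxycyclohex-1-ene-1-carboxylate | COC(=O)C1=C[C@@H](O)[C@@H](O)[C@H](O)C1 | intermediate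
3 | methyl (3R,4R,5S)-4,5-epoxy-3-hydroxycyclohex-1-ene-1-carboxylate | COC(=O)C1=C[C@@H](O)[C@H]2O[C@H]2C1 | intermediate
4 | methyl (3S,4S,5S)-4,5-epoxy-3-(phenylselanyl)cyclohex-1-ene-1-carboxylate | COC(=O)C1=C[C@H]([Se]c2ccccc2)[C@H]3O[C@H]3C1 | intermediate
5 | methyl (3S,4S,5R)-5-azido-4-hydroxy-3-(phenylselanyl)cyclohex-1-ene-1-carboxylate | COC(=O)C1=C[C@H]([Se]c2ccccc2)[C@@H](O)[C@H](N=[N+]=[N-])C1 | intermediate
6 | methyl (3S,4S,5R)-5-azido-4-hydroxy-3-(phenylseleninyl)cyclohex-1-ene-1-carboxylate | COC(=O)C1=C[C@H]([Se](=O)c2ccccc2)[C@@H](O)[C@H](N=[N+]=[N-])C1 | intermediate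
7 | methyl (1S,4R,5R)-5-azido-4-hydroxy-1-[(phenylselanyl)oxy]cyclohex-2-ene-1-carboxylate | COC(=O)[C@@]1(O[Se]c2ccccc2)C=C[C@@H](O)[C@H](N=[N+]=[N-])C1 | intermediate
8 | methyl (1S,4R,5R)-5-azido-1,4-dihydroxycyclohex-2-ene-1-carboxylate | COC(=O)[C@@]1(O)C=C[C@@H](O)[C@H](N=[N+]=[N-])C1 | intermediate
9 | (1S,4R,5R)-5-azido-1,4-dihydroxycyclohex-2-ene-1-carbaldehyde | O=C[C@@]1(O)C=C[C@@H](O)[C@H](N=[N+]=[N-])C1 | intermediate
10 | (1S,4R,5R)-5-azido-1-ethynylcyclohex-2-ene-1,4-diol | C#C[C@@]1(O)C=C[C@@H](O)[C@H](N=[N+]=[N-])C1 | intermediate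
11 | (1S,4R,5R)-5-azido-1-[(E)-2-(tributylstannyl)ethenyl]cyclohex-2-ene-1,4-diol | CCCC[Sn](CCCC)(CCCC)/C=C/[C@@]1(O)C=C[C@@H](O)[C@H](N=[N+]=[N-])C1 | intermediate
12 | (4S,6R)-6-azido-4-hydroxy-4-[(E)-2-(tributylstannyl)ethenyl]cyclohex-2-en-1-one | CCCC[Sn](CCCC)(CCCC)/C=C/[C@@]1(O)C=CC(=O)[C@H](N=[N+]=[N-])C1 | intermediate
13 | methyl (R)-lactate | C[C@@H](O)C(=O)OC | starting material
14 | methyl (R)-2-[(trifluoromethanesulfonyl)oxy]propanoate | C[C@@H](OS(=O)(=O)C(F)(F)F)C(=O)OC | intermediate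
15 | methyl (R)-2-methylhexanoate | CCCC[C@@H](C)C(=O)OC | intermediate
16 | (R)-2-methylhexanal | CCCC[C@@H](C)C=O | intermediate
17 | ethyl (2E,4R)-2,4-dimethyloct-2-enoate | CCCC[C@@H](C)/C=C(\C)C(=O)OCC | intermediate
18 | (2E,4R)-2,4-dimethyloct-2-enoic acid | CCCC[C@@H](C)/C=C(\C)C(=O)O | intermediate
19 | (2E,4R)-2,4-dimethyloct-2-enoyl chloride | CCCC[C@@H](C)/C=C(\C)C(=O)Cl | intermediate
20 | (4S)-4-hydroxy-6-imino-4-[(E)-2-(tributylstannyl)ethenyl]cyclohex-2-en-1-one | CCCC[Sn](CCCC)(CCCC)/C=C/[C@@]1(O)C=CC(=O)C(=N)C1 | intermediate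
21 | (4R)-2-amino-4-hydroxy-4-[(E)-2-(tributylstannyl)ethenyl]cyclohexa-2,5-dien-1-one | CCCC[Sn](CCCC)(CCCC)/C=C/[C@@]1(O)C=CC(=O)C(N)=C1 | intermediate
22 | (2E,4R)-N-[(3R)-3-hydroxy-6-oxo-3-[(E)-2-(tributylstannyl)ethenyl]cyclohexa-1,4-dien-1-yl]-2,4-dimethyloct-2-enamide | CCCC[C@@H](C)/C=C(\C)C(=O)NC1=C[C@@](O)(/C=C/[Sn](CCCC)(CCCC)CCCC)C=CC1=O | intermediate
23 | (2E,4R)-N-[(1S,5R,6R)-5-hydroxy-2-oxo-5-[(E)-2-(tributylstannyl)ethenyl]-7-oxabicyclo[4.1.0]hept-3-en-3-yl]-2,4-dimethyloct-2-enamide | CCCC[C@@H](C)/C=C(\C)C(=O)NC1=C[C@@](O)(/C=C/[Sn](CCCC)(CCCC)CCCC)[C@@H]2O[C@@H]2C1=O | intermediate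
24 | glutaconaldehyde potassium salt, potassium (1E,3E)-5-oxopenta-1,3-dien-1-olate | [K+].[O-]/C=C/C=C/C=O | starting material
25 | (2E,4E)-5-bromopenta-2,4-dienal | Br/C=C/C=C/C=O | intermediate
26 | (2E,4E)-5-bromopenta-2,4-dienoic acid | Br/C=C/C=C/C(=O)O | intermediate
27 | 2-amino-3-hydroxycyclopent-2-en-1-one hydrochloride | NC1=C(O)CCC1=O.Cl | starting material
28 | (2E,4E)-5-bromopenta-2,4-dienoyl chloride | Br/C=C/C=C/C(=O)Cl | intermediate
29 | (2E,4E)-5-bromo-N-(2-hydroxy-5-oxocyclopent-1-en-1-yl)penta-2,4-dienamide | Br/C=C/C=C/C(=O)NC1=C(O)CCC1=O | intermediate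
30 | (2E,4R)-N-[(1S,5S,6R)-5-hydroxy-5-[(1E,3E,5E)-7-[(2-hydroxy-5-oxocyclopent-1-en-1-yl)amino]-7-oxohepta-1,3,5-trien-1-yl]-2-oxo-7-oxabicyclo[4.1.0]hept-3-en-3-yl]-2,4-dimethyloct-2-enamide | CCCC[C@@H](C)/C=C(\C)C(=O)NC1=C[C@@](O)(/C=C/C=C/C=C/C(=O)NC2=C(O)CCC2=O)[C@@H]2O[C@@H]2C1=O | target

## Step count and risks

Total step count: 19. Longest linear sequence: 11 steps (steps 1–8, 14, 15 and 19, from 1).

The three steps most likely to fail:

Step 14 is the least precedented operation: the α-azido ketone must lose N2 cleanly and the resulting aminodienone is a poor nucleophile. The fallback makes the amide first and the unsaturation second. It sets out from 11: Staudinger reduction (PMe3, THF/H2O) gives the amino diol (1S,4R,5R)-5-amino-1-[(E)-2-(tributylstannyl)ethenyl]cyclohex-2-ene-1,4-diol F4. N-acylation with 19 (Et3N, CH2Cl2) gives the hydroxy amide (2E,4R)-N-[(1R,2R,5S)-2,5-dihydroxy-5-[(E)-2-(tributylstannyl)ethenyl]cyclohex-3-en-1-yl]-2,4-dimethyloct-2-enamide F5. MnO2 then gives the α-amido enone (2E,4R)-N-[(1R,5S)-5-hydroxy-2-oxo-5-[(E)-2-(tributylstannyl)ethenyl]cyclohex-3-en-1-yl]-2,4-dimethyloct-2-enamide F6. Dehydrogenation of the α-amido ketone with IBX in DMSO at 65 °C comes back to the route at 22; the tolerance of the vinylstannane to IBX would have to be checked.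

Step 3 asks for clean SN2 at a secondary allylic carbon next to an oxirane; SN2′ attack or elimination would erode the chirality transfer of step 5. The fallback installs selenium by opening a cyclic sulfite instead. It sets out from 2: SOCl2, Et3N, CH2Cl2 at 0 °C closes the cis-3,4-diol to the cyclic sulfite methyl (3R,4S,5R)-5-hydroxy-3,4-(sulfinyldioxy)cyclohex-1-ene-1-carboxylate F1. PhSeNa (from PhSeSePh and NaBH4, EtOH, 0 °C) opens it at the allylic C3 with inversion and loss of SO2 to the seleno diol methyl (3S,4S,5R)-4,5-dihydroxy-3-(phenylselanyl)cyclohex-1-ene-1-carboxylate F2. Mitsunobu cyclodehydration of the trans-4,5-diol (PPh3, DEAD, as in step 2) closes the oxirane and comes back to the route at 4.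

Step 6 runs a partial ester reduction on a substrate with two free hydroxyls and an azide; over-reduction is the likely failure. The fallback over-reduces on purpose and re-oxidises selectively. It sets out from 8: NaBH4 in MeOH at 0 °C reduces the α-hydroxy ester to the triol (1S,4R,5R)-5-azido-1-(hydroxymethyl)cyclohex-2-ene-1,4-diol F3. TEMPO/PhI(OAc)2 in CH2Cl2 then oxidises only the primary alcohol and comes back to the route at aldehyde 9, which is homologated to 10 under the second half of the step 6 conditions.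

## Further compounds

F1 | step 3 | methyl (3R,4S,5R)-5-hydroxy-3,4-(sulfinyldioxy)cyclohex-1-ene-1-carboxylate | COC(=O)C1=C[C@@H]2[C@@H](OS(=O)O2)[C@H](O)C1
F2 | step 3 | methyl (3S,4S,5R)-4,5-dihydroxy-3-(phenylselanyl)cyclohex-1-ene-1-carboxylate | COC(=O)C1=C[C@H]([Se]c2ccccc2)[C@@H](O)[C@H](O)C1
F3 | step 6 | (1S,4R,5R)-5-azido-1-(hydroxymethyl)cyclohex-2-ene-1,4-diol | OC[C@@]1(O)C=C[C@@H](O)[C@H](N=[N+]=[N-])C1
F4 | step 14 | (1S,4R,5R)-5-amino-1-[(E)-2-(tributylstannyl)ethenyl]cyclohex-2-ene-1,4-diol | N[C@@H]1C[C@@](O)(/C=C/[Sn](CCCC)(CCCC)CCCC)C=C[C@H]1O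
F5 | step 14 | (2E,4R)-N-[(1R,2R,5S)-2,5-dihydroxy-5-[(E)-2-(tributylstannyl)ethenyl]cyclohex-3-en-1-yl]-2,4-dimethyloct-2-enamide | CCCC[C@@H](C)/C=C(\C)C(=O)N[C@@H]1C[C@@](O)(/C=C/[Sn](CCCC)(CCCC)CCCC)C=C[C@H]1O
F6 | step 14 | (2E,4R)-N-[(1R,5S)-5-hydroxy-2-oxo-5-[(E)-2-(tributylstannyl)ethenyl]cyclohex-3-en-1-yl]-2,4-dimethyloct-2-enamide | CCCC[C@@H](C)/C=C(\C)C(=O)N[C@@H]1C[C@@](O)(/C=C/[Sn](CCCC)(CCCC)CCCC)C=CC1=O
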